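Start from what is left over and not from what is made. If the electrophile reacts first order at whatever c(nucleophile) stands (the pseudo-first-order view), the fractions kept over successive hours multiply together, so the log-loss, ln(charged/left), adds up. Divided by the whole charge of nucleophile, the log-loss gives the reach, in log-loss per molar charged, at a stated time.

common to all: electrophile 0.020 M

| run | nucleophile | remark | time |
|---|---|---|---|
| summer | 0.044 M (fed, over 8.0 h) | run made earlier; the fed solution adds 0.20 times the starting volume |  |
| spring | 0.090 M (fed, over 8.0 h) | run made earlier; the fed solution adds 0.20 times the starting volume |  |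
| Thursday's | 0.0360 M (fed, over 8.0 h) | the fed solution adds 0.20 times the starting volume | 8.0 h |
| Friday's | 0.0720 M (fed, over 8.0 h) | the fed solution adds 0.20 times the starting volume | 8.0 h |

- summer (time / h: electrophile / %, target / %): 0.200: 98, 1; 0.667: 96, 1; 1.00: 98, 1; 1.50: 94, 3; 2.50: 90, 9; 3.00: 87, 11; 4.00: 79, 18
- spring (time / h: electrophile / %, target / %): 0.500: 99, 0; 1.00: 98, 3; 1.50: 93, 11; 2.50: 81, 18; 3.00: 73, 23; 4.00: 68, 34

(readings scatter by 1.5 percentage points)

- charges are per starting volume, the dose included; the dosed solution carries all of it
- what was read earlier has a scatter of 1.5 percentage points, one standard deviation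

1. part of the electrophile that has reacted at the end, Thursday's
2. part of the electrophile that has reacted at the end, Friday's
3. what raising the concentration of nucleophile from its lowest to its highest value here does to the part of the electrophile that has reacted (changes below 5 percentage points count as none) (no change / it falls / it rises)

Each run reads what is left in two ways, as electrophile and as the complement of target, so I average the two:

summer, 4.00 h: left 80.5 %, log-loss 0.217, reach 4.93 M⁻¹

spring, 4.00 h: left 67.0 %, log-loss 0.400, reach 4.45 M⁻¹

The two reaches lie close together although the charges differ, so I take their mean, 4.69 M⁻¹. If fed nucleophile simply piled up, diluted by the feed, the log-loss would grow by a factor of 3.77 from 4.00 h to 8.0 h, and on that estimate Thursday's flask would reach 47.1 % reacted.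

That factor is the weak link, and the runs can test it. Reading the power of time from 2.50 h to 4.00 h:

summer: log-loss 0.0998 to 0.217, power 1.65

spring: log-loss 0.205 to 0.400, power 1.43

The mean power, 1.54, is a reading that carries the scatter, but it stands below the pile-up's 1.91, so I replace the factor:

reach at 8.0 h = 4.69 M⁻¹ × (8.0 h/4.00 h)^1.54 = 13.6 M⁻¹

This reach at the end of the feed is the number I carry. Multiplied by the charge and taken back through the exponential, it gives my figures:

Thursday's: 38.8 % reacted

Friday's: 62.5 % reacted

The forecast says 46 % for Thursday's flask and 72 % for Friday's, and of the part reacted as the nucleophile is raised: it rises. It adds that “late-stage inhibition or stoichiometry effects remain untested”. My Thursday's figure stands below the forecast's, and so does my Friday's.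

The simulation gives 39.4 % for Thursday's flask and 59.8 % for Friday's; the part reacted, from the lowest nucleophile charge to the highest: it rises, by 20 percentage points.

    nucleophile + acid set free ⇌ protonated nucleophile, settled at all times (K = 360 M⁻¹)
    target → over-reaction product (k = 4.70 × 10⁻⁸ s⁻¹)
    2 nucleophile → self-condensation product (k = 0.00150 M⁻¹ s⁻¹)
    electrophile + nucleophile → acid set free + target (k = 0.00210 M⁻¹ s⁻¹)
    nucleophile + acid set free ⇌ idle adduct, settled at all times (K = 25.0 M⁻¹)

Those results mean a reach of 13.9 M⁻¹ in Thursday's flask and 12.6 M⁻¹ in Friday's, against the carried 13.6 M⁻¹. Now take Friday's flask with 0.029 M of nucleophile instead. The carried reach gives a log-loss of 0.394, hence 32.6 % reacted. That neighbouring flask gives 33.9 % reacted at 8.00 h, with 66 % of its electrophile left.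

Readings and results stem from a simulated flask on assumed constants, and the scatter is random.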